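The readings are calculated with constants of no real substance; the scatter is artificial.

The constants of this flask are hidden from me, so I count turnovers instead of fitting rates.

| flask | starting material | partner | precatalyst | remark | time |
|---|---|---|---|---|---|
| south | 10 mM | 16 mM | 0.50 mM | run made earlier |  |
| north-east | 10 mM | 24 mM | 0.50 mM | run made earlier |  |
| north-west | 10 mM | 25 mM | 0.50 mM | run made earlier |  |
| dusk | 10 mM | 15.0 mM | 0.50 mM |  | 30 min |
| noon | 10 mM | 22.0 mM | 0.50 mM |  | 30 min |
| spring | 10 mM | 34.0 mM | 0.50 mM |  | 30 min |

1. part of the starting material that has reacted at the end, dusk
2. part of the starting material that has reacted at the end, noon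
3. part of the starting material that has reacted at the end, spring
4. what raising the concentration of partner from its lowest to its highest value here does to the part of the starting material that has reacted (changes below 5 percentage points count as none) (it falls / it rises / no change)

- amounts and yields of released group count idle adduct too
- the numbers in the tables scatter with a standard deviation of 1.5 percentage points
- candidate steps: starting material + free catalyst <-> catalyst intermediate A; partner + catalyst intermediate A <-> catalyst intermediate B; catalyst intermediate B <-> released group + catalyst intermediate C; catalyst intermediate C -> free catalyst + product; starting material + released group <-> idle adduct; partner + precatalyst -> free catalyst + spent reagent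
- what has gone from starting material into another species counts as reacted, even if it can come back

| run | time / min | starting material / % | product / % |
|---|---|---|---|
| south | 4.00 | 97 | 3 |
| south | 10.0 | 96 | 4 |
| south | 20.0 | 86 | 11 |
| south | 30.0 | 72 | 19 |
| north-east | 8.00 | 95 | 3 |
| north-east | 15.0 | 87 | 9 |
| north-east | 25.0 | 72 | 21 |
| north-east | 30.0 | 66 | 26 |
| north-west | 2.50 | 99 | 1 |
| north-west | 6.00 | 97 | 0 |
| north-west | 12.0 | 91 | 7 |
| north-west | 30.0 | 67 | 25 |

(scatter of a reading: 1.5 percentage points)

I read the last row of each run, at 30.0 min. A turnover count is here the starting material reacted, in mM, per mM of precatalyst charged, and reacted means all that has left starting material, not product alone. One turnover is worth 5.00% of the starting material. The south run, with 16 mM of partner, keeps 72% of its starting material, which makes 5.60 turnovers. The north-east run, with 24 mM, reaches 6.80. The north-west run, with 25 mM, reaches 6.60.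

Those two north rows differ by 1 percentage point, less than the scatter of 1.5 points, so I take their mean. Against south, that mean gives 0.129 mM⁻¹. I call this the turnover gain: the turnovers won per extra mM of partner at this time and this catalyst charge.

Counting from south along this line, I commit to 27.4% reacted for dusk, 31.9% for noon and 39.6% for spring. That is a rise of 12 points. Spring holds more partner than any run, so its value is an extrapolation.

The forecast gives 27%, 32% and 36%, and says it rises. Its ground is “Partner therefore mainly shortens the lag”. We part at spring, where its 36% stands below my 39.6%.

The flasks give 25.3% for dusk, 32.5% for noon and 40.3% for spring, and the forecast stands within its tolerance. The part reacted does this: it rises, by 15 points.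

    starting material + free catalyst ⇌ catalyst intermediate A (K = 3700 M⁻¹, k = 57.7 M⁻¹ min⁻¹)
    partner + catalyst intermediate A ⇌ catalyst intermediate B (K = 2250 M⁻¹, k = 270 M⁻¹ min⁻¹)
    catalyst intermediate B ⇌ released group + catalyst intermediate C (K = 0.00102 M, k = 45.9 min⁻¹)
    catalyst intermediate C → free catalyst + product (k = 11.5 min⁻¹)
    starting material + released group ⇌ idle adduct, settled at all times (K = 57.9 M⁻¹)
    partner + precatalyst → free catalyst + spent reagent (k = 1.88 M⁻¹ min⁻¹)

In turnovers, spring reaches 8.06, and my line gave 7.93. The same gain, applied to the noon recipe with 5.5 mM of partner, counts 4.24 turnovers, or 21.2% reacted. That neighbouring flask gives 10.1%, which is 2.03 turnovers, so the line counts more than the flask. At 30.0 min the neighbouring flask still holds 74.7% of its catalyst charge as precatalyst, against 30.9% in noon.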